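- The ratio of a plateau to its first slope is a time, and I reckon with it. In the south-east run the plateau 18.1%, divided by the first slope of 6.0% in 4.00 min, gives 12.1 min, and this stopping time, the time constant with which target levels off, is what I carry.

| flask | substrate | partner | temperature | remark | time |
|---|---|---|---|---|---|
| east | 7.6 mM | 5 equiv | 65 °C | run made earlier |  |
| south-east | 100 mM | 5 equiv | 80 °C | run made earlier |  |
| delta | 80 mM | 5.00 equiv | 80 °C |  | 2.0 h |
| theta | 12 mM | 5.00 equiv | 80 °C |  | 2.0 h |
| epsilon | 6.0 mM | 5.00 equiv | 80 °C |  | 2.0 h |
| eta | 30 mM | 5.00 equiv | 80 °C |  | 2.0 h |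
| beta | 20 mM | 5.00 equiv | 80 °C |  | 2.0 h |

| run | time / min | target / % |
|---|---|---|
| east | 10.0 | 0.3 |
| east | 15.0 | 0 |
| east | 25.0 | 1.2 |
| east | 40.0 | 1.5 |
| east | 80.0 | 1.7 |
| east | 120 | 2.5 |
| south-east | 4.00 | 6.0 |
| south-east | 12.0 | 10.6 |
| south-east | 20.0 | 13.9 |
| south-east | 30.0 | 16.2 |
| south-east | 50.0 | 18.1 |
| south-east | 60.0 | 18.0 |

(each reading ± 0.5 percentage points)

- what was read earlier has a scatter of 0.5 percentage points, one standard deviation

- the flasks put in order of amount of target, in percent of the substrate charged, best first, at 2.0 h (delta / theta / epsilon / eta / beta)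
- the amount of target, in percent of the substrate charged of the flask you put first, at 2.0 h
- the amount of target, in percent of the substrate charged of the flask you put last, at 2.0 h

- The asked 2.0 h holds 9.94 stopping times, so the flasks stand on their plateaus if they share this clock.
- But the east run gives 52.1 min, roughly, with a scatter of 0.5 percentage points on 1.2%. That run is colder and more dilute, so the clock may stretch as c(substrate) falls.
- I expect heating to shorten it, so I take the east value as an upper guess at 80 °C. Stretched in proportion to dilution, it gives epsilon 66.0 min, which is 1.82 stopping times, or 83.8% of its plateau.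
- The first slopes differ 31.3-fold for a 13.2-fold concentration, and I leave the remainder to temperature. So I read the slope as growing with c(substrate), as a bimolecular step does at fixed equivalents.
- Plateau is slope times stopping time. A fixed clock gives delta 14.5% and epsilon 1.09%. The stretched clocks give delta 18.1% and epsilon 4.97%.
- Full stretching levels the plateaus in this reckoning, but the east run's 2.5% at 65 °C against 18.1% at 80 °C does not look so, though temperature differs there as well. I keep the order by c(substrate) and commit to the midpoints: delta 16.3%, epsilon 3.03%.
- The forecast says delta > eta > beta > theta > epsilon, with 15.5% first and 1.5% last, on the ground that “all flasks have plateaued by 2 h”. Its low value stands below my midpoint of 3.03%.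
- The simulation gives delta > eta > beta > theta > epsilon, with delta at 16.9% and epsilon at 3.86%.

    target ⇌ isomer of the product (K = 0.520, k = 0.220 h⁻¹, Ea = 120 kJ mol⁻¹, ΔH = 21.0 kJ mol⁻¹)
    substrate + partner → target (k = 1.90 L mol⁻¹ h⁻¹, Ea = 93.0 kJ mol⁻¹)
    2 partner → self-condensation product (k = 4.00 L mol⁻¹ h⁻¹, Ea = 72.0 kJ mol⁻¹)
    substrate → side product A (k = 0.0840 h⁻¹, Ea = 126 kJ mol⁻¹)
    partner → decomposed reagent (k = 0.710 h⁻¹, Ea = 102 kJ mol⁻¹)
    2 substrate → side product B (k = 5.40 L mol⁻¹ h⁻¹, Ea = 62.0 kJ mol⁻¹)
    (constants at 80 °C)

- Delta is not at rest: at 2.00 h its target is made at 0.579 times the rate at which it is used up. Read at 30 min, delta stands at 14.6%; the carried 12.1 min, stretched to 15.1 min for its c(substrate) and rising towards 16.9%, gives 14.6%. Ten times the time takes epsilon's target from 3.86% to 3.70%. Over the same span delta's target goes from 16.9% to 14.8%, its substrate falls from 26.7% to 1.84%, and its side product B climbs from 43.9% to 57.0%.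

Readings and results are calculated for substances that don't exist; the scatter is artificial.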